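The data come from a simulation from invented constants.

The epsilon run and its two companions at higher reagent charges are what we hold for four new flasks, which differ in what goes in slowly and when.

| flask | substrate | reagent | remark | time |
|---|---|---|---|---|
| epsilon | 20 mM | 60 mM | run made earlier |  |
| zeta | 20 mM | 84 mM | run made earlier |  |
| theta | 20 mM | 130 mM | run made earlier |  |
| Monday's | 20 mM | 60.0 mM | everything together at the start | 15 d |
| Saturday's | 20 mM (fed, over 3.0 d) | 60.0 mM | all else is in the flask from the start; the feed brings no volume worth counting | 15 d |
| Tuesday's | 20 mM (fed, over 12 d) | 60.0 mM | all else is in the flask from the start; the feed brings no volume worth counting | 15 d |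
| Sunday's | 20 mM | 60.0 mM (fed, over 12 d) | all else is in the flask from the start; the feed brings no volume worth counting | 15 d |

| run | time / d | double product / % | triple product / % | substrate / % |
|---|---|---|---|---|
| epsilon | 0.625 | 10.9 | 4.0 | 53.1 |
| epsilon | 1.67 | 16.4 | 17.0 | 25.3 |
| epsilon | 3.00 | 12.0 | 24.8 | 14.3 |
| epsilon | 5.00 | 8.1 | 27.7 | 7.4 |
| epsilon | 6.00 | 6.5 | 26.3 | 6.1 |
| epsilon | 10.0 | 2.4 | 23.2 | 3.5 |
| zeta | 3.00 | 9.5 | 30.7 | 5.5 |
| zeta | 6.00 | 1.9 | 22.7 | 1.2 |
| zeta | 10.0 | 0.1 | 12.8 | 1.1 |
| zeta | 12.0 | 0 | 9.0 | 1.0 |
| zeta | 15.0 | 0.2 | 6.3 | 0 |
| zeta | 20.0 | 0.1 | 2.9 | 0 |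
| theta | 1.25 | 14.9 | 32.4 | 9.2 |
| theta | 2.50 | 4.8 | 27.1 | 2.2 |
| theta | 4.00 | 0.3 | 14.0 | 0 |
| theta | 6.00 | 0.1 | 4.3 | 0.6 |
| theta | 10.0 | 0.1 | 0.7 | 0 |
| theta | 20.0 | 0 | 0 | 0.3 |

(each reading ± 0.5 percentage points)

- a reading or a percentage of double product counts all its forms, free or not

- the flask with the highest share of double product in double product plus triple product ("all alike" if they lie within 1.5 percentage points) (Monday's / Saturday's / Tuesday's / Sunday's / all alike)
- share of double product in double product plus triple product at the end, Monday's
- share of double product in double product plus triple product at the end, Saturday's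
- share of double product in double product plus triple product at the end, Tuesday's
- share of double product in double product plus triple product at the end, Sunday's

Substrate in the epsilon run fell to 53.1 % by 0.625 d, which reads as a second-order constant k = 0.0169 /mM/d. Multiply k by the reagent charge and by the span left once the last of the feed is in. For Tuesday's this gives 3.04, and we call this product the contact number N: a yardstick reckoned as if reagent stood at its full charge, and not a count of lifetimes that the flask really has.

In a batch run the span is simply the time, so we read the share of double product against N in the earlier runs. The epsilon run at 3.00 d has N = 3.04 and a share of 32.6 %. The theta run, at its far higher charge, has N = 2.74 at 1.25 d and a share of 31.5 %. The epsilon run at 10.0 d has N = 10.1 and a share of 9.38 %.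

Monday's has N = 15.2 and Saturday's 12.2, both beyond that last reading, so we put both below 9.38 %. Tuesday's and Sunday's share 3.04, so we put both near 32.6 %, and the number cannot part them.

The forecast names Tuesday's, with 6 %, 7.5 %, 32 % and 8 % for Monday's, Saturday's, Tuesday's and Sunday's. It holds that “Sunday's reaches nearly the same reagent exposure as Monday's”, and there it differs from our reckoning.

The flasks give 6.32 %, 8.60 %, 24.7 % and 18.6 % in that order, with Tuesday's highest.

    reagent + mono adduct → double product (k = 1.00 /M/h)
    substrate + reagent → mono adduct (k = 0.790 /M/h)
    crystals ⇌ double product, rate k3*(cs3 - [double product]) while solid is left; crystals form when [double product] > cs3 (solubility = 16.0 mM, k = 0.190 /h)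
    reagent + double product → triple product (k = 1.30 /M/h)
    double product → over-reaction product (k = 0.0160 /h)
    reagent → decomposition product (k = 9.70 × 10⁻⁶ /h)
    reagent + triple product → tetra adduct (k = 0.440 /M/h)

At N = 3.04, Tuesday's and Sunday's both stand above Monday's, yet they differ by 6.1 percentage points, so N gives the grouping and not the value. Sunday's recipe dosed over 3.60 d has N = 11.5 and ends at 7.91 %, beside Saturday's 8.60 %. The step from double product to over-reaction product is one part of the spread: with that step taken away, the gap between Tuesday's and Monday's falls from 18 points to 8.7 points.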